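**Retrosynthetic overview**
- Target ⇐ its hexa-TBS ether (fluoride, last step).
- Hexa-TBS ether ⇐ bis(cis-epoxide) bisphenol: both rings C are cut at O1–C2; each ring-A phenol oxygen (future O1) opens a (2S,3S)-aryl epoxide at benzylic C2 with inversion, two 6-endo closures in one operation.
- Feature used: units 1 and 2 are both (2R,3R) and differ only at C4 (4R against 4S), so the two C4 atoms of the central ArCH–O–CHAr ether are mirror images. With alkyne or Z-alkene arms this core is meso, and one chiral oxidant puts the same epoxide on both C2–C3 arms.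
- Bis(cis-epoxide) ⇐ meso bis(Z-alkene) ⇐ meso bis(arylalkyne) (Lindlar, twofold Sonogashira) ⇐ meso bis(1-arylpropargyl) ether ⇐ copper/pybox propargylic etherification of an (S)-propargylic alcohol with the racemic propargylic acetate, both made from one ring-A aldehyde.
- Ring order: rings A and B are bought as 2,3,4-trihydroxybenzaldehyde and 4-iodophenol; the two rings C are formed together in the second-to-last step.

Key step: step 13

Abbreviations: TBS = tert-butyldimethylsilyl; ArA = 2-(allyloxy)-3,4-bis(TBSO)phenyl; ArB = 4-(TBSO)phenyl; flavan numbering (O1, C2, C3, C4; rings A, B, C) is used for both arms throughout.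

Assumption: the antipode of ProPhenol (step 3) is named for its usual sense of induction, and that of Ph-pybox (step 7) is chosen so that the new centre is R; because the bis-propargylic ether is meso, only the requirement that steps 3 and 7 induce opposite configurations matters, and the ProPhenol antipode is exchanged if the sense found in step 3 is the other one.

Remark: in the twofold steps 9–12 and in step 14 the partly reacted species are of the same kind as the products and are not numbered; only the half-cyclised intermediate of step 13 is.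

**Step 1**
Reactants: 1 2,3,4-trihydroxybenzaldehyde
Product: 2 2-hydroxy-3,4-bis(TBSO)benzaldehyde
Conditions: TBSCl (2.1 equiv), imidazole, DMF, 0 °C
Reagents that add atoms: tert-butyldimethylsilyl chloride, CC(C)(C)[Si](C)(C)Cl
Why: Phenol silylation with a silyl chloride and imidazole; O2–H is hydrogen-bonded to the ortho formyl group and is the least nucleophilic, so two equivalents should cap only O3 and O4.

**Step 2**
Reactants: 2 2-hydroxy-3,4-bis(TBSO)benzaldehyde
Product: 3 2-(allyloxy)-3,4-bis(TBSO)benzaldehyde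
Conditions: allyl alcohol, PPh3, DIAD, THF, 0 °C → rt
Reagents that add atoms: allyl alcohol, C=CCO
Why: Mitsunobu etherification of the acidic chelated phenol under neutral conditions, which avoids phenoxide-induced silyl migration from O3 and cleavage of the para-formyl aryl silyl ether; allyl is chosen because it can later be removed without acid or base.

**Step 3**
Reactants: 3 2-(allyloxy)-3,4-bis(TBSO)benzaldehyde; 4 ethynyltrimethylsilane
Product: 5 (R)-1-ArA-3-(trimethylsilyl)prop-2-yn-1-ol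
Conditions: Me2Zn (3 equiv), (S,S)-ProPhenol (10 mol%), Ph3P=O (20 mol%), toluene, 0 °C; aq NH4Cl
Reagents that add atoms: none
Why: Zinc–ProPhenol asymmetric alkynylation of an aromatic aldehyde: the alkynylzinc formed from 4 and Me2Zn is delivered by the dinuclear zinc–ligand complex to one face of the formyl group, which sets the carbinol centre (R by CIP, because the silylalkynyl branch outranks the aryl group).

**Step 4**
Reactants: 5 (R)-1-ArA-3-(trimethylsilyl)prop-2-yn-1-ol
Product: 6 (S)-1-ArA-prop-2-yn-1-ol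
Conditions: AgNO3 (10 mol%), 2,6-lutidine, acetone/H2O, rt
Reagents that add atoms: none
Why: Silver-catalysed protodesilylation of an alkynylsilane, selective for the C(sp)–Si bond over aryl O–Si bonds; the stereocentre is not touched and its descriptor changes from R to S only because the alkynyl branch loses silicon.

**Step 5**
Reactants: 3 2-(allyloxy)-3,4-bis(TBSO)benzaldehyde; 7 ethynylmagnesium bromide
Product: 8 rac-1-ArA-prop-2-yn-1-ol
Conditions: THF, −78 → 0 °C; aq NH4Cl
Reagents that add atoms: none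
Why: Grignard 1,2-addition of the acetylide to the aldehyde gives the racemic propargylic alcohol, which is sufficient for the electrophilic partner because its stereocentre is erased in step 7.

**Step 6**
Reactants: 8 rac-1-ArA-prop-2-yn-1-ol
Product: 9 rac-1-ArA-prop-2-yn-1-yl acetate
Conditions: Ac2O, Et3N, DMAP (cat.), CH2Cl2, 0 °C
Reagents that add atoms: acetic anhydride, CC(=O)OC(C)=O
Why: DMAP-catalysed acylation of the secondary alcohol installs the ester leaving group required for copper-catalysed propargylic substitution.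

**Step 7**
Reactants: 6 (S)-1-ArA-prop-2-yn-1-ol; 9 rac-1-ArA-prop-2-yn-1-yl acetate (1.5 equiv)
Product: 10 meso-(1R,1′S)-bis(1-ArA-prop-2-yn-1-yl) ether
Conditions: (CuOTf)2·C6H6 (5 mol%), Ph-pybox (10 mol%, whichever enantiomer leads to R at the new centre), iPr2NEt, CH2Cl2, −20 °C
Reagents that add atoms: none
Why: Copper-catalysed asymmetric propargylic etherification via a copper allenylidene: the monovalent copper acetylide of 9 loses acetate to a planar allenylidene, so both enantiomers of 9 converge, and the hydroxyl of 6 adds to the γ-carbon on the face left open by the pybox ligand to set the new centre as R, opposite to the untouched S centre of 6, which makes the ether meso.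

**Step 8**
Reactants: 11 4-iodophenol
Product: 12 tert-butyl(4-iodophenoxy)dimethylsilane
Conditions: TBSCl, imidazole, DMF, rt
Reagents that add atoms: tert-butyldimethylsilyl chloride, CC(C)(C)[Si](C)(C)Cl
Why: Standard silylation of a phenol gives the ring-B coupling partner.

**Step 9**
Reactants: 10 meso-(1R,1′S)-bis(1-ArA-prop-2-yn-1-yl) ether; 12 tert-butyl(4-iodophenoxy)dimethylsilane (2.2 equiv)
Product: 13 meso-(1R,1′S)-bis(1-ArA-3-ArB-prop-2-yn-1-yl) ether
Conditions: Pd(PPh3)2Cl2 (5 mol%), CuI (10 mol%), Et3N, THF, rt, argon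
Reagents that add atoms: none
Why: Twofold Sonogashira coupling of the two terminal alkynes with the aryl iodide; the ether stereocentres are not involved, and the aryl allyl ethers should not be ionised by zerovalent palladium because no soft nucleophile is present to trap a π-allyl complex.

**Step 10**
Reactants: 13 meso-(1R,1′S)-bis(1-ArA-3-ArB-prop-2-yn-1-yl) ether
Product: 14 meso-(1R,1′S,2Z,2′Z)-bis(1-ArA-3-ArB-prop-2-en-1-yl) ether
Conditions: H2 (1 atm), Pd/CaCO3–Pb(OAc)2 (Lindlar catalyst), quinoline, EtOAc, rt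
Reagents that add atoms: none
Why: Lindlar semihydrogenation delivers H2 syn on the poisoned palladium surface to give both Z-alkenes; quinoline and stopping after two equivalents of H2 should spare the monosubstituted allyl ethers and the benzylic C–O bonds.

**Step 11**
Reactants: 14 meso-(1R,1′S,2Z,2′Z)-bis(1-ArA-3-ArB-prop-2-en-1-yl) ether
Product: 15 bis(cis-epoxide): (4R)-arm and (4S)-arm ether, each arm ArA-CH(O–)-[(2S,3S)-cis-epoxide]-ArB
Conditions: (S,S)-(salen)MnCl [salen = N,N′-bis(3,5-di-tert-butylsalicylidene)cyclohexane-1,2-diamine dianion] (2 × 5 mol%), 4-phenylpyridine N-oxide, aq NaOCl (pH 11.3), CH2Cl2, 0 °C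
Reagents that add atoms: sodium hypochlorite, [Na+].[O-]Cl
Why: Jacobsen–Katsuki epoxidation of cis-disubstituted styrenyl alkenes is reagent-controlled, and the (S,S) catalyst is expected, by analogy with cis-β-methylstyrene and cis-cinnamate esters, to give the (S)-benzylic cis-epoxide on each enantiotopic arm, so the meso diene is desymmetrised to the (2S,3S,4R)/(2S,3S,4S) bis-epoxide while the unconjugated allyl ethers react far more slowly.

**Step 12**
Reactants: 15 bis(cis-epoxide) bis(allyl ether)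
Product: 16 bis(cis-epoxide) bisphenol: as 15 with both ring-A O2 positions as free OH (arms 2S,3S,4R and 2S,3S,4S)
Conditions: Pd(PPh3)4 (10 mol%), morpholine (4 equiv), THF, 0 °C, argon; rapid filtration through Et3N-deactivated silica, used at once
Reagents that add atoms: none
Why: Tsuji–Trost deallylation: zerovalent palladium ionises each aryl allyl ether to a π-allyl complex that morpholine captures, which frees the two ring-A phenols under nearly neutral conditions that should leave the aryl epoxides, the aryl silyl ethers and all stereocentres untouched.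

**Step 13**
Reactants: 16 bis(cis-epoxide) bisphenol
Product: 18 hexakis-O-TBS ether of the target (unit 1 2R,3R,4R; unit 2 2R,3R,4S; TBS on O7/O8/O4′ of both units), via half-cyclised epoxyphenol 17 (not isolated)
Conditions: PPTS (20 mol%), 4 Å MS, CH2Cl2, −40 → −20 °C
Reagents that add atoms: none
Why: The pyridinium acid hydrogen-bonds to each epoxide oxygen and the neighbouring ring-A phenol oxygen attacks the benzylic epoxide carbon C2 anti to the departing oxygen, an SN2-like acid-catalysed intramolecular epoxide opening of the kind known for closing flavan-3-ols from 2-hydroxyaryl aryl-epoxides. Each pyran ring (ring C of unit 1 and ring C of unit 2) closes in the 6-endo-tet mode by O1–C2 bond formation; the first closure gives 17 (drawn with ring C of unit 1 closed; the other order is equally possible) and the second gives 18. The two new stereocentres are the two C2 atoms, each set by inversion of the (2S)-epoxide carbon to (2R), so each cis-epoxide becomes a 2,3-cis flavan-3-ol, while C3 (epoxide oxygen kept as 3-OH) and C4 are carried over unchanged. The step needs 6-endo over 5-exo regioselectivity and SN2 over SN1 fidelity: the first is secured by benzylic activation of C2 through the 4-silyloxyphenyl ring and by C3 being hindered and inductively deactivated by the adjacent C4–O bond, the second by the weak acid, the low temperature and the phenol held within reach of C2. Because both epoxides are (2S,3S) while C4 is R on one arm and S on the other, the same event gives the 3,4-cis unit 1 on one side and the 3,4-trans unit 2 on the other without differentiating the ends.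

**Step 14**
Reactants: 18 hexakis-O-TBS ether of the target
Product: 19 target, (2R,3R,4R)-2-(4-hydroxyphenyl)-4-{[(2R,3R,4S)-3,7,8-trihydroxy-2-(4-hydroxyphenyl)chroman-4-yl]oxy}chromane-3,7,8-triol
Conditions: Bu4NF/AcOH (1:1, 8 equiv), THF, 0 °C, argon
Reagents that add atoms: none
Why: Fluoride-mediated cleavage of the six aryl silyl ethers (Si–F bond formation), buffered with acetic acid so that the phenoxides are protonated at once and the bis-benzylic C4–O–C4 ether and the catechols should survive; no stereocentre is touched.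

**Compound list**
1 | 2,3,4-trihydroxybenzaldehyde | O=Cc1ccc(O)c(O)c1O | starting material
2 | 2-hydroxy-3,4-bis(TBSO)benzaldehyde | O=Cc1ccc(O[Si](C)(C)C(C)(C)C)c(O[Si](C)(C)C(C)(C)C)c1O | intermediate
3 | 2-(allyloxy)-3,4-bis(TBSO)benzaldehyde | O=Cc1ccc(O[Si](C)(C)C(C)(C)C)c(O[Si](C)(C)C(C)(C)C)c1OCC=C | intermediate
4 | ethynyltrimethylsilane | C#C[Si](C)(C)C | starting material
5 | (R)-1-[2-(allyloxy)-3,4-bis(TBSO)phenyl]-3-(trimethylsilyl)prop-2-yn-1-ol | C[Si](C)(C)C#C[C@@H](c1ccc(O[Si](C)(C)C(C)(C)C)c(O[Si](C)(C)C(C)(C)C)c1OCC=C)O | intermediate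
6 | (S)-1-[2-(allyloxy)-3,4-bis(TBSO)phenyl]prop-2-yn-1-ol | C#C[C@@H](c1ccc(O[Si](C)(C)C(C)(C)C)c(O[Si](C)(C)C(C)(C)C)c1OCC=C)O | intermediate
7 | ethynylmagnesium bromide | C#C[Mg]Br | starting material
8 | rac-1-[2-(allyloxy)-3,4-bis(TBSO)phenyl]prop-2-yn-1-ol | C#CC(O)c1ccc(O[Si](C)(C)C(C)(C)C)c(O[Si](C)(C)C(C)(C)C)c1OCC=C | intermediate
9 | rac-1-[2-(allyloxy)-3,4-bis(TBSO)phenyl]prop-2-yn-1-yl acetate | C#CC(OC(C)=O)c1ccc(O[Si](C)(C)C(C)(C)C)c(O[Si](C)(C)C(C)(C)C)c1OCC=C | intermediate
10 | meso-(1R,1′S)-bis{1-[2-(allyloxy)-3,4-bis(TBSO)phenyl]prop-2-yn-1-yl} ether | C#C[C@@H](c1ccc(O[Si](C)(C)C(C)(C)C)c(O[Si](C)(C)C(C)(C)C)c1OCC=C)O[C@@H](c1ccc(O[Si](C)(C)C(C)(C)C)c(O[Si](C)(C)C(C)(C)C)c1OCC=C)C#C | intermediate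
11 | 4-iodophenol | Oc1ccc(I)cc1 | starting material
12 | tert-butyl(4-iodophenoxy)dimethylsilane | CC(C)(C)[Si](C)(C)Oc1ccc(I)cc1 | intermediate
13 | meso-(1R,1′S)-bis{1-[2-(allyloxy)-3,4-bis(TBSO)phenyl]-3-[4-(TBSO)phenyl]prop-2-yn-1-yl} ether | CC(C)(C)[Si](C)(C)Oc1ccc(cc1)C#C[C@@H](c1ccc(O[Si](C)(C)C(C)(C)C)c(O[Si](C)(C)C(C)(C)C)c1OCC=C)O[C@@H](c1ccc(O[Si](C)(C)C(C)(C)C)c(O[Si](C)(C)C(C)(C)C)c1OCC=C)C#Cc1ccc(O[Si](C)(C)C(C)(C)C)cc1 | intermediate
14 | meso-(1R,1′S,2Z,2′Z)-bis{1-[2-(allyloxy)-3,4-bis(TBSO)phenyl]-3-[4-(TBSO)phenyl]prop-2-en-1-yl} ether | CC(C)(C)[Si](C)(C)Oc1ccc(cc1)/C=C\[C@@H](c1ccc(O[Si](C)(C)C(C)(C)C)c(O[Si](C)(C)C(C)(C)C)c1OCC=C)O[C@@H](c1ccc(O[Si](C)(C)C(C)(C)C)c(O[Si](C)(C)C(C)(C)C)c1OCC=C)/C=C\c1ccc(O[Si](C)(C)C(C)(C)C)cc1 | intermediate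
15 | (R)-ArA[(2S,3S)-3-ArB-oxiran-2-yl]methyl (S)-ArA[(2S,3S)-3-ArB-oxiran-2-yl]methyl ether (bis(cis-epoxide), ring-A O2 as allyl ethers) | CC(C)(C)[Si](C)(C)Oc1ccc(cc1)[C@@H]2O[C@@H]2[C@@H](c3ccc(O[Si](C)(C)C(C)(C)C)c(O[Si](C)(C)C(C)(C)C)c3OCC=C)O[C@@H](c3ccc(O[Si](C)(C)C(C)(C)C)c(O[Si](C)(C)C(C)(C)C)c3OCC=C)[C@H]2O[C@H]2c1ccc(O[Si](C)(C)C(C)(C)C)cc1 | intermediate
16 | bis(cis-epoxide) bisphenol: as 15 with 2-hydroxy-3,4-bis(TBSO)phenyl in place of ArA on both arms | CC(C)(C)[Si](C)(C)Oc1ccc(cc1)[C@@H]2O[C@@H]2[C@@H](c3ccc(O[Si](C)(C)C(C)(C)C)c(O[Si](C)(C)C(C)(C)C)c3O)O[C@@H](c3ccc(O[Si](C)(C)C(C)(C)C)c(O[Si](C)(C)C(C)(C)C)c3O)[C@H]2O[C@H]2c1ccc(O[Si](C)(C)C(C)(C)C)cc1 | intermediate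
17 | half-cyclised epoxyphenol: (2R,3R,4R)-7,8-bis(TBSO)-2-[4-(TBSO)phenyl]chroman-3-ol whose O4 carries the (4S)-carbinyl (2S,3S)-epoxide arm with free ring-A phenol | CC(C)(C)[Si](C)(C)Oc1ccc([C@H]2Oc3c(ccc(O[Si](C)(C)C(C)(C)C)c3O[Si](C)(C)C(C)(C)C)[C@@H](O[C@@H](c4ccc(O[Si](C)(C)C(C)(C)C)c(O[Si](C)(C)C(C)(C)C)c4O)[C@H]5O[C@H]5c6ccc(O[Si](C)(C)C(C)(C)C)cc6)[C@H]2O)cc1 | intermediate (not isolated)
18 | hexakis-O-TBS ether of the target: (2R,3R,4R)-7,8-bis(TBSO)-2-[4-(TBSO)phenyl]-4-{[(2R,3R,4S)-3-hydroxy-7,8-bis(TBSO)-2-[4-(TBSO)phenyl]chroman-4-yl]oxy}chroman-3-ol | CC(C)(C)[Si](C)(C)Oc1ccc([C@H]2Oc3c(ccc(O[Si](C)(C)C(C)(C)C)c3O[Si](C)(C)C(C)(C)C)[C@@H](O[C@H]3c4ccc(O[Si](C)(C)C(C)(C)C)c(O[Si](C)(C)C(C)(C)C)c4O[C@H](c4ccc(O[Si](C)(C)C(C)(C)C)cc4)[C@@H]3O)[C@H]2O)cc1 | intermediate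
19 | (2R,3R,4R)-2-(4-hydroxyphenyl)-4-{[(2R,3R,4S)-3,7,8-trihydroxy-2-(4-hydroxyphenyl)chroman-4-yl]oxy}chromane-3,7,8-triol | Oc1ccc([C@H]2Oc3c(ccc(O)c3O)[C@@H](O[C@H]3c4ccc(O)c(O)c4O[C@H](c4ccc(O)cc4)[C@@H]3O)[C@H]2O)cc1 | target

**Step count**
Total: 14 steps. Longest linear sequence: 11 steps (1, 2, 3, 4, 7, 9, 10, 11, 12, 13, 14).

**Steps most likely to fail**

Step 13 (key step). The benzylic C2–O bond of the 4-silyloxyphenyl epoxide may ionise before the phenol arrives (SN1 opening), which would erode the 2,3-cis relationship. Side paths are hydride shift to the C3 ketone (Meinwald rearrangement) and acid-induced ionisation of the C4–O–C4 ether next to the free ortho-phenol. The fallback removes the donor from ring B; it sets out from 10 and 11 and rejoins the route at 19. 4-Iodophenol 11 is acylated (pivaloyl chloride, pyridine) to 4-iodophenyl pivalate F1. F1 is coupled twice with 10 under the Sonogashira conditions of step 9 to give the bis(4-pivaloyloxyphenyl)alkyne ether F2. Lindlar semihydrogenation as in step 10 gives the bis(Z-alkene) F3, Jacobsen–Katsuki epoxidation as in step 11 gives the bis(cis-epoxide) F4, and deallylation as in step 12 gives the bisphenol F5. With a 4-acyloxyphenyl group the C2–O bond should no longer ionise on its own, so closure with camphorsulfonic acid (CH2Cl2, 0 °C) should proceed by clean inversion to the bis-flavan dipivalate F6. iBu2AlH (CH2Cl2, −78 °C) then cleaves the two aryl pivalates to the bis(4′-phenol) F7, and Bu4NF/AcOH as in step 14 gives 19.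

Step 7. The hindered secondary alcohol 6 may capture the copper allenylidene too slowly, so that acetate 9 is lost to elimination, hydrolysis or oligomerisation. The product may also re-ionise at its electron-rich propargylic carbons and drift toward a mixture of diastereomers. The fallback gives up stereocontrol in the C–O bond formation; it sets out from 8 and rejoins at 10. Racemic 8 is dimerised by dehydrative etherification with a catalytic Lewis acid (Bi(OTf)3, 4 Å MS, CH2Cl2, 0 °C, short reaction time to outrun Meyer–Schuster rearrangement). The propargylic cation is trapped by a second molecule of 8 without facial preference, so 10 should form together with the racemic C2-symmetric diastereomer, rac-(1S,1′S)-bis(1-ArA-prop-2-yn-1-yl) ether F8. F8 is removed by chromatography or crystallisation and only 10 is carried on; steps 3, 4 and 6 then become unnecessary.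

Step 11. Facial selectivity may be poor on the arm where the catalyst and the C4 stereocentre are mismatched. Cis-to-trans leakage through the radical intermediate of the stepwise oxygen transfer is possible, and the doubly activated C4–H bonds may be oxidised. The fallback changes the oxidant class; it sets out from 14 and rejoins at 15. Shi-type epoxidation with the chiral oxazolidinone-bearing sugar ketone developed for cis-alkenes (antipode chosen for the (S)-benzylic epoxide; KHSO5 as 2KHSO5·KHSO4·K2SO4, K2CO3 buffer at about pH 10.5, MeCN/dimethoxymethane, 0 °C) transfers oxygen from a dioxirane in one concerted step. This cannot isomerise the alkene and should leave terminal allyl ethers alone; it makes no new compound.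

**Further compounds**
F1 | step 13 | 4-iodophenyl pivalate | CC(C)(C)C(=O)Oc1ccc(I)cc1
F2 | step 13 | meso-(1R,1′S)-bis{1-[2-(allyloxy)-3,4-bis(TBSO)phenyl]-3-[4-(pivaloyloxy)phenyl]prop-2-yn-1-yl} ether | CC(C)(C)C(=O)Oc1ccc(cc1)C#C[C@@H](c1ccc(O[Si](C)(C)C(C)(C)C)c(O[Si](C)(C)C(C)(C)C)c1OCC=C)O[C@@H](c1ccc(O[Si](C)(C)C(C)(C)C)c(O[Si](C)(C)C(C)(C)C)c1OCC=C)C#Cc1ccc(OC(=O)C(C)(C)C)cc1
F3 | step 13 | meso-(2Z,2′Z)-bis{1-[2-(allyloxy)-3,4-bis(TBSO)phenyl]-3-[4-(pivaloyloxy)phenyl]prop-2-en-1-yl} ether | CC(C)(C)C(=O)Oc1ccc(cc1)/C=C\[C@@H](c1ccc(O[Si](C)(C)C(C)(C)C)c(O[Si](C)(C)C(C)(C)C)c1OCC=C)O[C@@H](c1ccc(O[Si](C)(C)C(C)(C)C)c(O[Si](C)(C)C(C)(C)C)c1OCC=C)/C=C\c1ccc(OC(=O)C(C)(C)C)cc1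
F4 | step 13 | bis(cis-epoxide) bis(allyl ether) with 4-(pivaloyloxy)phenyl as ring B (arms 2S,3S,4R and 2S,3S,4S) | CC(C)(C)C(=O)Oc1ccc(cc1)[C@@H]2O[C@@H]2[C@@H](c3ccc(O[Si](C)(C)C(C)(C)C)c(O[Si](C)(C)C(C)(C)C)c3OCC=C)O[C@@H](c3ccc(O[Si](C)(C)C(C)(C)C)c(O[Si](C)(C)C(C)(C)C)c3OCC=C)[C@H]2O[C@H]2c1ccc(OC(=O)C(C)(C)C)cc1
F5 | step 13 | bis(cis-epoxide) bisphenol with 4-(pivaloyloxy)phenyl as ring B | CC(C)(C)C(=O)Oc1ccc(cc1)[C@@H]2O[C@@H]2[C@@H](c3ccc(O[Si](C)(C)C(C)(C)C)c(O[Si](C)(C)C(C)(C)C)c3O)O[C@@H](c3ccc(O[Si](C)(C)C(C)(C)C)c(O[Si](C)(C)C(C)(C)C)c3O)[C@H]2O[C@H]2c1ccc(OC(=O)C(C)(C)C)cc1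
F6 | step 13 | target as its 7,8,7″,8″-tetrakis-O-TBS 4′,4‴-di-O-pivaloyl derivative | CC(C)(C)C(=O)Oc1ccc([C@H]2Oc3c(ccc(O[Si](C)(C)C(C)(C)C)c3O[Si](C)(C)C(C)(C)C)[C@@H](O[C@H]3c4ccc(O[Si](C)(C)C(C)(C)C)c(O[Si](C)(C)C(C)(C)C)c4O[C@H](c4ccc(OC(=O)C(C)(C)C)cc4)[C@@H]3O)[C@H]2O)cc1
F7 | step 13 | target as its 7,8,7″,8″-tetrakis-O-TBS ether (free 4′-phenols) | Oc1ccc([C@H]2Oc3c(ccc(O[Si](C)(C)C(C)(C)C)c3O[Si](C)(C)C(C)(C)C)[C@@H](O[C@H]3c4ccc(O[Si](C)(C)C(C)(C)C)c(O[Si](C)(C)C(C)(C)C)c4O[C@H](c4ccc(O)cc4)[C@@H]3O)[C@H]2O)cc1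
F8 | step 7 | rac-(1S,1′S)-bis{1-[2-(allyloxy)-3,4-bis(TBSO)phenyl]prop-2-yn-1-yl} ether (one enantiomer drawn) | C#C[C@@H](c1ccc(O[Si](C)(C)C(C)(C)C)c(O[Si](C)(C)C(C)(C)C)c1OCC=C)O[C@H](c1ccc(O[Si](C)(C)C(C)(C)C)c(O[Si](C)(C)C(C)(C)C)c1OCC=C)C#C
F0 | step 11 | none | none
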